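**Retrosynthetic overview**

1. The target is reached last by hydrogenolysis of the ring B benzyl ether and benzyl ester of a protected depside.
2. Ring A is built on the preformed depside ester by cutting C1A–C2A and C5A–C6A. The C2A(OH)–C3A(Cl)–C4A(OMe) triad plus C5A is the O–C(Cl)–C(O)–CH3 chain of methyl 2-chloroacetoacetate; C1A (carbonyl-bearing) and C6A (propyl-bearing) are the alkyne carbons of a hex-2-ynoate.
3. The diene partner is 2-chloro-1,3-dimethoxy-1-trimethylsilyloxybutadiene, made from methyl 2-chloroacetoacetate via the methyl enol ether and the silyl ketene acetal.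
4. The dienophile is hex-2-ynoic acid esterified onto the C4B phenol of benzyl 2-(benzyloxy)-4-hydroxy-6-propylbenzoate, prepared from 5-propylresorcinol by formylation, O4-allyl/O2-benzyl differentiation, oxidation, benzyl ester formation and deallylation.
5. Ring order: ring B is bought as the resorcinol; ring A is formed by (4+2) cycloaddition and aromatization.

Key step: step 10

Remark: ring A is the chlorinated benzoyl ring (C1A ester carbonyl, C2A OH, C3A Cl, C4A OMe, C5A H, C6A propyl); ring B is the benzoic acid ring (C1B CO2H, C2B OH, C4B O-acyl, C6B propyl).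
Remark: the enol ether and the diene are drawn as single geometric isomers; either isomer or a mixture converges, because these double bonds end up in the arene.

Step 1
Reactants: 1 5-propylbenzene-1,3-diol
Product: 3 2,4-dihydroxy-6-propylbenzaldehyde, via iminium salt 2 (not isolated)
Conditions: POCl3, DMF, 0 °C → rt; then H2O, 50 °C
Reagents that add atoms: N,N-dimethylformamide CN(C)C=O; water O
Why: Vilsmeier–Haack formylation, in which the chloroiminium ion attacks the position between OH and propyl (para to the other OH), the site at which 5-alkylresorcinols are known to formylate, and hydrolysis of iminium salt 2 releases the aldehyde.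

Step 2
Reactants: 3 2,4-dihydroxy-6-propylbenzaldehyde
Product: 4 2-hydroxy-4-(prop-2-en-1-yloxy)-6-propylbenzaldehyde
Conditions: allyl bromide (1.05 equiv), K2CO3 (1.0 equiv), acetone, rt → 40 °C
Reagents that add atoms: allyl bromide C=CCBr
Why: Williamson etherification should be selective for O4, because the C2 hydroxyl is held in a hydrogen bond to the aldehyde and is less acidic than the para hydroxyl.

Step 3
Reactants: 4 2-hydroxy-4-(prop-2-en-1-yloxy)-6-propylbenzaldehyde
Product: 5 2-(benzyloxy)-4-(prop-2-en-1-yloxy)-6-propylbenzaldehyde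
Conditions: BnBr, K2CO3, DMF, 60 °C
Reagents that add atoms: benzyl bromide BrCc1ccccc1
Why: Williamson etherification under more forcing conditions alkylates the remaining chelated phenol, and the allyl ether is inert.

Step 4
Reactants: 5 2-(benzyloxy)-4-(prop-2-en-1-yloxy)-6-propylbenzaldehyde
Product: 6 2-(benzyloxy)-4-(prop-2-en-1-yloxy)-6-propylbenzoic acid
Conditions: NaClO2, NaH2PO4, 2-methylbut-2-ene (excess), t-BuOH/THF/H2O, rt
Reagents that add atoms: sodium chlorite [Na+].[O-]Cl=O
Why: Pinnick oxidation converts the hindered, electron-rich aldehyde into the acid, while excess 2-methylbut-2-ene traps HOCl before it can chlorinate ring B or add to the allyl group.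

Step 5
Reactants: 6 2-(benzyloxy)-4-(prop-2-en-1-yloxy)-6-propylbenzoic acid
Product: 7 benzyl 2-(benzyloxy)-4-(prop-2-en-1-yloxy)-6-propylbenzoate
Conditions: BnBr, K2CO3, DMF, rt
Reagents that add atoms: benzyl bromide BrCc1ccccc1
Why: Carboxylate O-alkylation (SN2 on benzyl bromide) is insensitive to the two ortho substituents that would slow an acyl-substitution esterification.

Step 6
Reactants: 7 benzyl 2-(benzyloxy)-4-(prop-2-en-1-yloxy)-6-propylbenzoate
Product: 8 benzyl 2-(benzyloxy)-4-hydroxy-6-propylbenzoate
Conditions: Pd(PPh3)4 (2 mol%), morpholine, THF, rt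
Reagents that add atoms: none
Why: Tsuji–Trost-type deallylation, in which zerovalent palladium ionizes the aryl allyl ether to a π-allyl complex that morpholine intercepts, leaving benzyl ether and benzyl ester untouched.

Step 7
Reactants: 8 benzyl 2-(benzyloxy)-4-hydroxy-6-propylbenzoate; 9 hex-2-ynoic acid
Product: 10 benzyl 2-(benzyloxy)-4-(hex-2-ynoyloxy)-6-propylbenzoate
Conditions: DCC, DMAP (5 mol%), CH2Cl2, 0 °C → rt
Reagents that add atoms: none
Why: Steglich esterification of an unhindered phenol with an acid that has no ortho substituents yet, run cold with only catalytic DMAP to limit conjugate addition to the ynoate.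

Step 8
Reactants: 11 methyl 2-chloro-3-oxobutanoate
Product: 13 methyl (2Z)-2-chloro-3-methoxybut-2-enoate, via dimethyl ketal 12 (not isolated)
Conditions: HC(OMe)3 (neat), H2SO4 (cat.), rt; then distillation from the acid catalyst
Reagents that add atoms: trimethyl orthoformate COC(OC)OC
Why: Acid-catalysed ketalization with orthoformate followed by loss of methanol is the standard route from acetoacetates to 3-methoxybut-2-enoates, and the acidic C2–H between chlorine and ester should favour the elimination.

Step 9
Reactants: 13 methyl (2Z)-2-chloro-3-methoxybut-2-enoate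
Product: 15 {[(1Z)-2-chloro-1,3-dimethoxybuta-1,3-dien-1-yl]oxy}trimethylsilane, via lithium dienolate 14 (not isolated)
Conditions: LiN(i-Pr)2, THF, −78 °C; then Me3SiCl, −78 °C → rt; hexane, filtration, used crude
Reagents that add atoms: chlorotrimethylsilane C[Si](C)(C)Cl
Why: Vinylogous (γ) deprotonation of the methyl group and O-silylation of the dienolate is the standard preparation of 1-alkoxy-1-silyloxy dienes of the Brassard type, and with no α-hydrogen only the C4 methyl can be deprotonated.

Step 10
Reactants: 10 benzyl 2-(benzyloxy)-4-(hex-2-ynoyloxy)-6-propylbenzoate; 15 {[(1Z)-2-chloro-1,3-dimethoxybuta-1,3-dien-1-yl]oxy}trimethylsilane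
Product: 18 benzyl 2-(benzyloxy)-4-[(3-chloro-2-hydroxy-4-methoxy-6-propylbenzoyl)oxy]-6-propylbenzoate, via cyclohexadiene cycloadduct 16 (not isolated), via aryl trimethylsilyl ether 17 (not isolated)
Conditions: 15 (3 equiv), toluene, 110 °C, sealed tube; then 1 M HCl, THF, rt
Reagents that add atoms: none
Why: The electron-rich diene 15, whose HOMO coefficient is largest at the terminal CH2, adds to the electron-poor aryl ynoate 10 in a concerted but asynchronous normal-electron-demand (4+2) cycloaddition, the CH2 terminus bonding to the β-carbon (C5A–C6A) and the ketene acetal carbon to the α-carbon (C1A–C2A), so that ring A closes as the six-membered cyclohexa-1,4-diene 16 by intermolecular cycloaddition. Cycloadduct 16 should then lose methanol across C2A/C5A, driven by aromatization, to give silyl ether 17, and dilute acid removes the silyl group to leave the C2A phenol hydrogen-bonded to the ester carbonyl. The closest known reaction type is the Diels–Alder/aromatization of 1-alkoxy-1-silyloxy-1,3-dienes with alkynoates to give salicylates. No stereocentre is created in the product, since the acetal carbon of 16 is transient and the diene geometry is erased. The step needs regioselectivity, secured by the matched polarization of ketene acetal diene and ynoate, and it needs cycloaddition to outrun silyl transfer to protic groups, which is why the ring B phenol and acid are benzyl-protected. Chlorine and the methyl ether arrive with the diene, so no arene chlorination or selective O-methylation is required, and the depside ester already exists before its two ortho substituents are made.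

Step 11
Reactants: 18 benzyl 2-(benzyloxy)-4-[(3-chloro-2-hydroxy-4-methoxy-6-propylbenzoyl)oxy]-6-propylbenzoate
Product: 19 3-chlorodivaricatic acid, 4-[(3-chloro-2-hydroxy-4-methoxy-6-propylbenzoyl)oxy]-2-hydroxy-6-propylbenzoic acid
Conditions: H2 (1 atm), 10% Pd/C, EtOAc, rt, stopped after uptake of 2 equiv H2
Reagents that add atoms: none
Why: Catalytic hydrogenolysis cleaves the benzyl ester and the benzyl aryl ether much faster than an aryl C–Cl bond in neutral ethyl acetate without base, and the depside ester and methyl ether are inert.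

**Compound list**

1 | 5-propylbenzene-1,3-diol | CCCc1cc(O)cc(O)c1 | starting material
2 | [(2,4-dihydroxy-6-propylphenyl)methylidene]dimethyliminium dichlorophosphate | CCCc1cc(O)cc(O)c1C=[N+](C)C.[O-]P(=O)(Cl)Cl | intermediate
3 | 2,4-dihydroxy-6-propylbenzaldehyde | CCCc1cc(O)cc(O)c1C=O | intermediate
4 | 2-hydroxy-4-(prop-2-en-1-yloxy)-6-propylbenzaldehyde | CCCc1cc(OCC=C)cc(O)c1C=O | intermediate
5 | 2-(benzyloxy)-4-(prop-2-en-1-yloxy)-6-propylbenzaldehyde | CCCc1cc(OCC=C)cc(OCc2ccccc2)c1C=O | intermediate
6 | 2-(benzyloxy)-4-(prop-2-en-1-yloxy)-6-propylbenzoic acid | CCCc1cc(OCC=C)cc(OCc2ccccc2)c1C(=O)O | intermediate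
7 | benzyl 2-(benzyloxy)-4-(prop-2-en-1-yloxy)-6-propylbenzoate | CCCc1cc(OCC=C)cc(OCc2ccccc2)c1C(=O)OCc1ccccc1 | intermediate
8 | benzyl 2-(benzyloxy)-4-hydroxy-6-propylbenzoate | CCCc1cc(O)cc(OCc2ccccc2)c1C(=O)OCc1ccccc1 | intermediate
9 | hex-2-ynoic acid | CCCC#CC(=O)O | starting material
10 | benzyl 2-(benzyloxy)-4-(hex-2-ynoyloxy)-6-propylbenzoate | CCCC#CC(=O)Oc1cc(CCC)c(C(=O)OCc2ccccc2)c(OCc2ccccc2)c1 | intermediate
11 | methyl 2-chloro-3-oxobutanoate | CC(=O)C(Cl)C(=O)OC | starting material
12 | methyl 2-chloro-3,3-dimethoxybutanoate | COC(=O)C(Cl)C(C)(OC)OC | intermediate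
13 | methyl (2Z)-2-chloro-3-methoxybut-2-enoate | COC(=O)/C(Cl)=C(\C)OC | intermediate
14 | lithium (1E)-2-chloro-1,3-dimethoxybuta-1,3-dien-1-olate | [Li+].C=C(OC)/C(Cl)=C(\OC)[O-] | intermediate
15 | {[(1Z)-2-chloro-1,3-dimethoxybuta-1,3-dien-1-yl]oxy}trimethylsilane | C=C(OC)/C(Cl)=C(\OC)O[Si](C)(C)C | intermediate
16 | benzyl 2-(benzyloxy)-4-({5-chloro-4,6-dimethoxy-2-propyl-6-[(trimethylsilyl)oxy]cyclohexa-1,4-dien-1-yl}carbonyloxy)-6-propylbenzoate, racemic at the acetal carbon | CCCC1=C(C(=O)Oc2cc(CCC)c(C(=O)OCc3ccccc3)c(OCc3ccccc3)c2)C(OC)(O[Si](C)(C)C)C(Cl)=C(OC)C1 | intermediate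
17 | benzyl 2-(benzyloxy)-4-({3-chloro-4-methoxy-6-propyl-2-[(trimethylsilyl)oxy]benzoyl}oxy)-6-propylbenzoate | CCCc1cc(OC)c(Cl)c(O[Si](C)(C)C)c1C(=O)Oc1cc(CCC)c(C(=O)OCc2ccccc2)c(OCc2ccccc2)c1 | intermediate
18 | benzyl 2-(benzyloxy)-4-[(3-chloro-2-hydroxy-4-methoxy-6-propylbenzoyl)oxy]-6-propylbenzoate | CCCc1cc(OC(=O)c2c(CCC)cc(OC)c(Cl)c2O)cc(OCc2ccccc2)c1C(=O)OCc1ccccc1 | intermediate
19 | 3-chlorodivaricatic acid | CCCc1cc(OC(=O)c2c(CCC)cc(OC)c(Cl)c2O)cc(O)c1C(=O)O | target

**Step count**

Total: 11 steps. Longest linear sequence: 9 steps (steps 1–7, 10, 11); the diene branch is steps 8–9.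

**Steps most likely to fail**

Step 10. The β-propyl ynoate is a sluggish dienophile and the chlorine lowers the diene HOMO, so thermal decomposition or silyl migration of the diene may outrun cycloaddition. The C4A enol ether of the cycloadduct may also hydrolyse before aromatization. The fallback gives up the cycloaddition, makes ring A by directed metalation and joins it to ring B by a classical depside esterification. It sets out from 1 and comes back at 18.
- 1 is O-methylated (Me2SO4, K2CO3, acetone) to 1,3-dimethoxy-5-propylbenzene F1.
- Lithiation between the two methoxy groups (n-BuLi, THF, 0 °C) and quenching with C2Cl6 gives 2-chloro-1,3-dimethoxy-5-propylbenzene F2, which fixes the chlorine position.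
- Rieche formylation (Cl2CHOMe, TiCl4, CH2Cl2, 0 °C) at the only type of open position gives 3-chloro-2,4-dimethoxy-6-propylbenzaldehyde F3.
- Chelation-controlled demethylation of the methoxy group ortho to the aldehyde (BCl3, CH2Cl2, −78 → 0 °C) gives 3-chloro-2-hydroxy-4-methoxy-6-propylbenzaldehyde F4.
- Chlorite oxidation (NaClO2, sulfamic acid, aqueous dioxane) gives 3-chloro-2-hydroxy-4-methoxy-6-propylbenzoic acid F5.
- F5 is condensed with phenol 8 through the mixed trifluoroacetic anhydride (TFAA, toluene, rt) to give 18.

Step 11. Hydrodechlorination of ring A may compete with the slower cleavage of the hindered benzyl ester. The fallback replaces reduction by Lewis-acid debenzylation. It sets out from 18 and comes back at 19: BCl3 with pentamethylbenzene as benzyl cation scavenger in CH2Cl2 at −78 °C should cleave both benzyl groups while the methyl ether, the aryl chloride and the depside ester persist. It makes no new compound.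

Step 8. The α-chloro ketal may fail to lose methanol cleanly on distillation, or the chloro keto ester may decompose under the acid. The fallback reverses the order of methylation and chlorination. It sets out from commercial methyl (2E)-3-methoxybut-2-enoate F6 and comes back at 13: ionic chlorination at C2 with N-chlorosuccinimide in MeCN, followed by Et3N to bring any deconjugated isomer back into conjugation, should give 13. Either alkene isomer would give the same dienolate 14 in step 9.

**Further compounds**

F1 | step 10 | 1,3-dimethoxy-5-propylbenzene | CCCc1cc(OC)cc(OC)c1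
F2 | step 10 | 2-chloro-1,3-dimethoxy-5-propylbenzene | CCCc1cc(OC)c(Cl)c(OC)c1
F3 | step 10 | 3-chloro-2,4-dimethoxy-6-propylbenzaldehyde | CCCc1cc(OC)c(Cl)c(OC)c1C=O
F4 | step 10 | 3-chloro-2-hydroxy-4-methoxy-6-propylbenzaldehyde | CCCc1cc(OC)c(Cl)c(O)c1C=O
F5 | step 10 | 3-chloro-2-hydroxy-4-methoxy-6-propylbenzoic acid | CCCc1cc(OC)c(Cl)c(O)c1C(=O)O
F0 | step 11 | none | none
F6 | step 8 | methyl (2E)-3-methoxybut-2-enoate | CO/C(C)=C/C(=O)OC
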